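Assumption: ring positions are written as ring letter plus locant (position 1 of rings B to G carries the oxygen coming from the preceding ring; A1 carries the oxygen to ring B). All hydroxyls travel as methyl ethers. The target has no stereocentre; the one stereocentre met on the way (the carbinol carbon of 9 and of 15, both racemic) is destroyed by the ring expansion. The cyclobutenone 15 and the quinone 16 were compared ring by ring with the target and need no correction. Compounds 1, 2, 5, 7 and 19 are taken as commercial. Dichloroacetylene 3 is toxic and explosive when neat; it is generated and consumed in solution in step 1 only, under argon with a scrubbed vent, and is never isolated.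

## Structural features

The target, C42H30O24, is a linear phlorethol-type heptamer: seven benzene rings A to G held together only by six diaryl ether oxygens and carrying eighteen free phenolic hydroxyls. There is no stereocentre, so no question of neighbouring stereocentres arises. Ring A is a 2,4,6-trihydroxyphenyl ether, rings B, D and F are 1,4-dioxygenated with hydroxyls at positions 3 and 5, rings C and E carry five contiguous oxygens (ether oxygens at 1 and 6, hydroxyls at 3, 4 and 5, hydrogen at 2), and ring G is a 3,4,5-trihydroxyphenyl ether. Each ether oxygen sits on one carbon flanked by two oxygen substituents (A1, B4, C6, D4, E6, F4); its other carbon has two free ortho positions in four of the ethers (B1, D1, F1, G1) but only one in B4–O–C1 and D4–O–E1. These two tri-ortho-substituted ethers are the real difficulty, since rings C and E offer no place for an SNAr activating group and a copper coupling would have to unite two hindered partners. Fragile points are the free polyphenol with its pyrogallol and hydroxyhydroquinone units (air oxidation, worst in base), the hydroquinones met on the way (air), and the dichlorovinyl ethers, ynol ethers and cyclobutenones (acid). Ring E has para oxygens at E3 and E6 and vicinal oxygens at E4 and E5, which is the pattern of a 2,3-dialkoxy-1,4-benzoquinone descended from a squarate ester; the key step uses this by growing ring E on the D4 oxygen and closing the E6–E1 bond, and ring C shows the same pattern (C3/C6, C4/C5).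

## Logic of the disconnections

22 from 21. All eighteen O–H bonds are traced back to O–CH3 bonds. Methyl is the one phenol mask that tolerates n-BuLi, 138 °C and hot phosphate with copper alike, so every intermediate is a neutral ether and the polyphenol exists only after the last step. The price is an exhaustive eighteen-fold cleavage, which asks for a large excess of BBr3 and oxygen-free isolation.

21 from 18 and 20. The E6–O–F1 ether is cut at the O–F1 bond. F1 has two free ortho positions, so the crowding lies only on the E6 oxygen, which acts as nucleophile toward an unhindered aryl bromide; two rings are removed at once (5 + 2). The forward step must couple a phenol flanked by an aryloxy and a methoxy group, the most demanding copper coupling of the route.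

20 from 1 and 19. The F4–O–G1 ether is cut at the O–G1 bond for the same reason (F4 flanked by two methoxyls, G1 open). Both pieces are commercial, so the dimer costs one step. The forward coupling must leave the C–Br bond at F1 alone, which points to an oxidative boronic acid coupling at room temperature.

18 from 17 from 16. The E3 O–CH3 bond is cut and the ring-E hydroquinone is taken back to the quinone, the oxidation level at which the ring expansion delivers ring E. The forward steps must tell the two hydroxyls apart: the E3 hydroxyl has a free ortho position and two meta oxygen substituents (less hindered, more acidic), while the E6 hydroxyl lies between two oxygen substituents, so one equivalent of a small electrophile should choose E3.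

16 from 15. Ring E is opened at the E6–E1 bond, which leaves the four-membered ring with its alkyne side chain. The tri-ortho-substituted ether D4–O–E1 thereby becomes an ether oxygen on an sp carbon, where crowding no longer matters, and all five oxygens of ring E are accounted for at once. The forward step must close the six-membered and not the five-membered ring, on heating alone.

15 from 13 and 7 (through 14). The bond between the carbinol carbon (future E3) and the alkyne carbon (future E2) is cut. 7 supplies E3 to E6 with the E4 and E5 methoxyls, and the two carbons on the D4 oxygen become E1 and E2. The forward step needs exact control of the base (two equivalents of n-BuLi, no ortho-lithiation of the methoxyarenes) and a single addition to one carbonyl of 7.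

13 from 12 and 4. The C6–O–D1 ether is cut at the O–D1 bond. D1 is unhindered, and ring D arrives with its D4 oxygen already bearing the two-carbon unit, so no protecting group is spent on D4 and the tetramer never has to be handled as a free phenol. The forward coupling puts the hindered oxygen on the nucleophile and must leave the dichlorovinyl ether (two vinyl C–Cl bonds, one vinyl C–H) untouched.

12 from 11 from 10 from 9; 9 from 6 and 7 (through 8). Ring C is taken apart exactly as ring E: methyl ether at C3, hydroquinone, quinone, C6–C1 bond, carbinol–alkyne bond. B4–O–C1 is the second tri-ortho-substituted ether and yields to the same answer, and the ring growth is first run on a small substrate. The demands are those of the ring-E sequence.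

6 from 5 and 4. The A1–O–B1 ether is cut at the O–B1 bond (A1 flanked by two methoxyls, B1 open). 4 serves a second time, now as ring B, so one building block covers rings B and D. The forward coupling needs the electron-rich phenoxide of 5 kept from air and, again, a dichlorovinyl ether that survives.

4 from 1 and 2 (through 3). The enol ether O–C bond is cut. The hindered phenoxide only has to add to a linear two-carbon electrophile, so both difficult ethers begin as an O–C(sp2) bond made without steric penalty. The hazardous in-flask intermediate 3 is needed in one operation only, on the cheapest substrate of the route. The forward step must leave the aryl bromide alone and consume 3 as fast as it forms.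

## Other disconnections considered

Alternative 1: The cut is made on ring B: the O–B1 bond of the A–O–B ether and the two methoxy C–O bonds at B3 and B5 are all traced to C–F bonds of one arene. In one pot the phenoxide of 5 would take the fluoride para to the formyl group of 2,4,6-trifluorobenzaldehyde A1 and NaOMe the two ortho fluorides, giving 2,6-dimethoxy-4-(2,4,6-trimethoxyphenoxy)benzaldehyde A2; no ring closes. A Dakin-type oxidation would turn A2 into the dimer AB phenol A3, and dichlorovinylation of A3 as in step 1 would meet the route at 6.
- In its favour: no metal, no protecting group, an unhindered and strongly activated carbon for the hindered phenoxide, and a formyl group that first activates all three positions and then becomes the B4 oxygen. The dichlorovinyl ether of the dimer would never see hot copper and phosphate; on that point it is the better.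
- Against it: the ortho fluorides are activated too, so the first substitution need not be clean, and methoxide could displace the para aryloxy group once it is in place or add to the aldehyde.
- Structure: it answers only the A–O–B ether, which the chosen plan also finds easy (step 2). Rings C and E have no place for an activating group, so the two tri-ortho-substituted ethers stay unsolved and the ring growth of steps 4 and 9 would still be needed.
- Mechanism: addition–elimination through a Meisenheimer adduct is at least the equal of the copper coupling of step 2 in reliability and the better in cost.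
- Step economy: A2, A3 and the dichlorovinylation are three operations to 6 against two (steps 1 and 2), and 3 would have to be generated a second time, while 4 is needed for step 7 in any case; here the chosen plan is the better.

Alternative 2: The cut is the A5–A6 carbon–carbon bond, so ring A would be built last on a finished hexamer. Base would fold the triketide diester A4 (dimethyl 2-aryloxy-3,5-dioxoheptanedioate bound to the hexamer BCDEFG through the B1 oxygen): the terminal active methylene attacks the far ester carbonyl in an intramolecular Claisen condensation, and enolisation gives the heptamer A5 with ring A as a methyl 3-aryloxy-2,4,6-trihydroxybenzoate.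
- In its favour: the step is biomimetic, ionic and mild, and ring A arrives with free hydroxyls, so fifteen and not eighteen methyl ethers remain to be cleaved. On that point it is the better.
- Against it: ring A is the one ring that can be bought complete (5) and its ether is the least hindered. In a 3,5-dioxo ester such as A4, O-acylation with closure of a pyranone ring competes with the wanted C-acylation. A5 still needs ester hydrolysis and decarboxylation.
- Structure: the hexamer part of A4 contains both tri-ortho-substituted ethers and rings C and E, so nothing of the core difficulty is removed. On stereochemistry the plans are equal: none arises in either.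
- Mechanism: an ionic chain folding with an ambident nucleophile stands against a unimolecular thermal rearrangement with one competing closure.
- Step economy: attaching and extending the chain, cyclising and removing the ester would replace the single coupling of step 2 by at least four operations at the end of the longest sequence, which is worse.

Alternative 3: The cuts are the D2–D3 and D5–D6 bonds of the central ring. The dienolate of the glutaconate A6 (dimethyl 3-aryloxypent-2-enedioate carrying trimer ABC on the C6 oxygen) would be C-acylated twice by the malonyl dichloride A7 (carrying trimer EFG on the E1 oxygen), closing ring D as the heptamer A8, a dimethyl 4,6-dihydroxy-2,5-bis(aryloxy)isophthalate.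
- In its favour: the union is 3 + 1 + 3 with ring D formed in the joining step, so on convergence it is the better. The hindered D1 and D4 oxygens are attached before ring D is aromatic, the same principle as the chosen ring growth, so on that idea the two plans are equal. D3 and D5 arrive as free hydroxyls.
- Against it: A7 carries an acidic hydrogen between two acid chloride groups and should lose HCl readily (ketene formation). The dienolate of A6 is ambident, and after the first C-acylation O-acylation with pyranone closure is the usual course of malonyl dichlorides. A8 must then lose two esters from a fully substituted ring (hindered saponification, double decarboxylation).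
- Structure: A6 needs trimer ABC with the tri-ortho-substituted B4–O–C1 ether and A7 needs a ring E with five oxygens and differentiated E1/E6, so both would still call for the ring growth used here or for a hard coupling.
- Mechanism: an intermolecular double acylation with a chemoselectivity question at each stage stands against an intramolecular rearrangement.
- Step economy: with the longest sequence of the chosen plan at thirteen steps the gain in length would be small, and the total number of operations would not be lower.

Key step: step 9

## Route

Abbreviation used in names: "ABCD-oxy" is the 4-{6-[2,6-dimethoxy-4-(2,4,6-trimethoxyphenoxy)phenoxy]-2,3,4-trimethoxyphenoxy}-2,6-dimethoxyphenoxy group (tetramer bound through its D4 oxygen).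

Step 1
Reactants: 1 4-bromo-2,6-dimethoxyphenol; 2 trichloroethylene
Product: 4 5-bromo-2-{[(E)-1,2-dichloroethenyl]oxy}-1,3-dimethoxybenzene, via dichloroacetylene 3 (not isolated)
Conditions: K2CO3, DMF, 70 °C, Ar
Reagents that add atoms: none
Why: The base eliminates HCl from 2 to give 3, the phenoxide of 1 adds to it and anti protonation gives the (E)-1,2-dichlorovinyl ether, the standard preparation of aryl dichlorovinyl ethers; the linear acetylene is indifferent to the two ortho methoxyls and the aryl bromide does not react with carbonate. This one operation supplies the two-carbon unit for both ring C and ring E.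

Step 2
Reactants: 5 2,4,6-trimethoxyphenol; 4 5-bromo-2-{[(E)-1,2-dichloroethenyl]oxy}-1,3-dimethoxybenzene
Product: 6 2-{[(E)-1,2-dichloroethenyl]oxy}-1,3-dimethoxy-5-(2,4,6-trimethoxyphenoxy)benzene (dichlorovinyl ether of dimer AB)
Conditions: CuI (10 mol %), picolinic acid (20 mol %), K3PO4, DMSO, 90 °C, Ar
Reagents that add atoms: none
Why: Ullmann ether synthesis with a picolinate-ligated monovalent copper catalyst; the hindrance lies only on the phenoxide of 5, while the C–Br carbon of 4 has two free ortho positions. The vinyl C–Cl bonds are far less reactive toward this catalyst than the aryl bromide, and the only vinyl hydrogen is cis to the chlorine on the neighbouring carbon, so loss of HCl should need an organolithium base and not phosphate.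

Step 3
Reactants: 6 dichlorovinyl ether of dimer AB; 7 dimethyl squarate
Product: 9 racemic 4-hydroxy-2,3-dimethoxy-4-{[2,6-dimethoxy-4-(2,4,6-trimethoxyphenoxy)phenoxy]ethynyl}cyclobut-2-en-1-one, via lithium aryloxyacetylide 8 (not isolated)
Conditions: n-BuLi (2.2 equiv), THF, −78 to −40 °C; then added to 7 (1.3 equiv), THF, −78 °C; aq NH4Cl; Et3N-washed SiO2
Reagents that add atoms: none
Why: n-BuLi removes the vinyl proton, LiCl is lost and chlorine–lithium exchange leaves the acetylide 8, which adds 1,2 to one of the two equivalent carbonyls of 7; inverse addition to excess 7 prevents a second addition. The carbinol stereocentre forms racemic and disappears in step 4.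

Step 4
Reactants: 9 cyclobutenone of dimer AB
Product: 10 5-[2,6-dimethoxy-4-(2,4,6-trimethoxyphenoxy)phenoxy]-2,3-dimethoxy-1,4-benzoquinone (trimer ABC with ring C as quinone)
Conditions: p-xylene (0.02 M), 138 °C, Ar
Reagents that add atoms: none
Why: Moore rearrangement, the same ring expansion as the key step on the smaller substrate: 4π ring opening to the alkynylvinylketene, closure of the ketene carbon onto the oxygen-bearing alkyne carbon (C6–C1 bond) and hydrogen transfer give ring C as the quinone. It also tests the aryloxyalkyne in this reaction before the tetramer is committed.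

Step 5
Reactants: 10 trimer ABC quinone
Product: 11 5-[2,6-dimethoxy-4-(2,4,6-trimethoxyphenoxy)phenoxy]-2,3-dimethoxybenzene-1,4-diol (trimer ABC hydroquinone; hydroxyls at C3 and C6)
Conditions: Na2S2O4, EtOAc/H2O, rt, Ar
Reagents that add atoms: none
Why: Dithionite reduction of a 1,4-benzoquinone, a fast two-electron, two-proton transfer that leaves the aryl ethers untouched; the product is kept under argon and used at once.

Step 6
Reactants: 11 trimer ABC hydroquinone
Product: 12 6-[2,6-dimethoxy-4-(2,4,6-trimethoxyphenoxy)phenoxy]-2,3,4-trimethoxyphenol (trimer ABC phenol; free hydroxyl at C6)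
Conditions: MeI (1.05 equiv), K2CO3 (1.1 equiv), acetone, 0 °C to rt, Ar
Reagents that add atoms: iodomethane, CI
Why: Williamson methylation of the mono-phenoxide; the C3 hydroxyl has a free ortho position and two meta oxygen substituents (less hindered, more acidic), whereas the C6 hydroxyl lies between the aryloxy and a methoxy group, so one equivalent of MeI should go to the C3 oxygen.

Step 7
Reactants: 12 trimer ABC phenol; 4 5-bromo-2-{[(E)-1,2-dichloroethenyl]oxy}-1,3-dimethoxybenzene
Product: 13 (E)-1,2-dichloro-1-(ABCD-oxy)ethene (dichlorovinyl ether of tetramer ABCD at the D4 oxygen)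
Conditions: CuI (20 mol %), picolinic acid (40 mol %), K3PO4, DMSO, 90 °C, Ar
Reagents that add atoms: none
Why: Ullmann ether synthesis as in step 2; the hindered C6 phenoxide is the nucleophile, the bromide carbon (future D1) has two free ortho positions, and 4 can be used in excess. Ring D thus arrives with the future E1 and E2 carbons already on its hindered D4 oxygen.

Step 8
Reactants: 13 dichlorovinyl ether of tetramer ABCD; 7 dimethyl squarate
Product: 15 racemic 4-hydroxy-2,3-dimethoxy-4-[(ABCD-oxy)ethynyl]cyclobut-2-en-1-one, via lithium aryloxyacetylide 14 (not isolated)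
Conditions: n-BuLi (2.2 equiv), THF, −78 to −40 °C; then added to 7 (1.3 equiv), THF, −78 °C; aq NH4Cl; Et3N-washed SiO2
Reagents that add atoms: none
Why: Acetylide formation and 1,2-addition to one carbonyl of 7 as in step 3; low temperature and two equivalents of n-BuLi keep ortho-lithiation of the methoxyarenes from competing. The tertiary hydroxyl is left free because its hydrogen is the one delivered to E2 in step 9; the stereocentre is racemic and transient.

Step 9
Reactants: 15 cyclobutenone of tetramer ABCD
Product: 16 5-(ABCD-oxy)-2,3-dimethoxy-1,4-benzoquinone (pentamer with ring E as quinone)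
Conditions: p-xylene (0.02 M), 138 °C, Ar
Reagents that add atoms: none
Why: This is a Moore rearrangement of a 4-alkynyl-4-hydroxycyclobutenone. Heating opens the four-membered ring by a conrotatory 4π electrocyclic process in which the donor hydroxyl turns outward, so the alkynyl group ends up cis to the ketene. The ketene carbon (future E6) then bonds to the remote, oxygen-bearing alkyne carbon (future E1) in a six-membered, endo-dig closure that gives a diradical with a σ-radical at E2 and an oxygen-centred radical; transfer of the hydroxyl hydrogen from the E3 oxygen to E2 gives the quinone. The closest known reaction is the thermal conversion of squarate-derived 4-alkynyl-4-hydroxy-2,3-dialkoxycyclobutenones into 2,3-dialkoxy-1,4-benzoquinones; the only change is an aryloxy group on the alkyne terminus. No stereocentre is formed and the carbinol stereocentre of 15 vanishes. The selectivity needed is this six-membered closure over exo-dig closure onto the near alkyne carbon, which would give an alkylidenecyclopentenedione through an exocyclic vinyl radical; an oxygen substituent gives that σ-radical no conjugative stabilisation, unlike aryl, silyl or ester groups, so the six-ring path should dominate. The aryloxy group has no β-hydrogen, so the retro-ene loss that limits alkyl ynol ethers at this temperature cannot occur, and dilution under argon suppresses bimolecular reactions of the ketene. Because the D4–O–E1 ether is already in place as the ynol ether, ring E forms with all five oxygens positioned.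

Step 10
Reactants: 16 pentamer quinone
Product: 17 5-(ABCD-oxy)-2,3-dimethoxybenzene-1,4-diol (pentamer hydroquinone; hydroxyls at E3 and E6)
Conditions: Na2S2O4, EtOAc/H2O, rt, Ar
Reagents that add atoms: none
Why: Dithionite reduction of the quinone as in step 5; the hydroquinone is used at once under argon.

Step 11
Reactants: 17 pentamer hydroquinone
Product: 18 6-(ABCD-oxy)-2,3,4-trimethoxyphenol (pentamer ABCDE phenol; free hydroxyl at E6)
Conditions: MeI (1.05 equiv), K2CO3 (1.1 equiv), acetone, 0 °C to rt, Ar
Reagents that add atoms: iodomethane, CI
Why: Selective Williamson methylation as in step 6; the E3 hydroxyl is the less hindered and the more acidic one, and the E6 hydroxyl, shielded by the bulky tetramer ether and a methoxy group, should stay free.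

Step 12
Reactants: 1 4-bromo-2,6-dimethoxyphenol; 19 (3,4,5-trimethoxyphenyl)boronic acid
Product: 20 5-bromo-1,3-dimethoxy-2-(3,4,5-trimethoxyphenoxy)benzene (dimer FG bromide)
Conditions: Cu(OAc)2 (1 equiv), pyridine, 4 Å MS, CH2Cl2, air, rt
Reagents that add atoms: none
Why: Chan–Lam coupling: the aryl group passes from boron to divalent copper, the hindered phenoxide binds and the C–O bond forms by reductive elimination from trivalent copper at room temperature. Aryl bromides are inert under these conditions, so the F1 bromide is kept for step 13.

Step 13
Reactants: 18 pentamer ABCDE phenol; 20 dimer FG bromide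
Product: 21 octadeca-O-methyl ether of the target (heptamer A to G with all eighteen hydroxyls as methyl ethers)
Conditions: CuI (20 mol %), picolinic acid (40 mol %), K3PO4, DMSO, 100 °C, Ar
Reagents that add atoms: none
Why: Ullmann ether synthesis of the same kind as steps 2 and 7; the E6 phenoxide is hindered but the C–Br carbon F1 has two free ortho positions, and 20 can be used in excess.

Step 14
Reactants: 21 octadeca-O-methyl heptamer
Product: 22 CNP0292517.0 (free heptamer)
Conditions: BBr3 (excess), CH2Cl2, −78 °C to rt; MeOH then H2O, Ar
Reagents that add atoms: none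
Why: Lewis acid ether cleavage: BBr3 binds each methoxy oxygen and bromide attacks the methyl carbon (SN2), while diaryl ethers have no sp3 carbon and survive. Hydrolysis of the aryl borates under argon frees the eighteen hydroxyls.

## Compound list

1 | 4-bromo-2,6-dimethoxyphenol | COc1cc(Br)cc(OC)c1O | starting material
2 | trichloroethylene | ClC=C(Cl)Cl | starting material
3 | dichloroacetylene (not isolated) | ClC#CCl | intermediate
4 | 5-bromo-2-{[(E)-1,2-dichloroethenyl]oxy}-1,3-dimethoxybenzene | Cl/C=C(Cl)\Oc1c(OC)cc(Br)cc1OC | intermediate
5 | 2,4,6-trimethoxyphenol | COc1cc(OC)c(O)c(OC)c1 | starting material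
6 | 2-{[(E)-1,2-dichloroethenyl]oxy}-1,3-dimethoxy-5-(2,4,6-trimethoxyphenoxy)benzene (dichlorovinyl ether of dimer AB) | Cl/C=C(Cl)\Oc2c(OC)cc(Oc1c(OC)cc(OC)cc1OC)cc2OC | intermediate
7 | dimethyl squarate (3,4-dimethoxycyclobut-3-ene-1,2-dione) | COC1=C(OC)C(=O)C1=O | starting material
8 | lithium [2,6-dimethoxy-4-(2,4,6-trimethoxyphenoxy)phenoxy]acetylide (not isolated) | [Li]C#COc2c(OC)cc(Oc1c(OC)cc(OC)cc1OC)cc2OC | intermediate
9 | racemic 4-hydroxy-2,3-dimethoxy-4-{[2,6-dimethoxy-4-(2,4,6-trimethoxyphenoxy)phenoxy]ethynyl}cyclobut-2-en-1-one | COC3=C(OC)C(O)(C#COc2c(OC)cc(Oc1c(OC)cc(OC)cc1OC)cc2OC)C3=O | intermediate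
10 | 5-[2,6-dimethoxy-4-(2,4,6-trimethoxyphenoxy)phenoxy]-2,3-dimethoxy-1,4-benzoquinone (trimer ABC quinone) | COC3=C(OC)C(=O)C(Oc2c(OC)cc(Oc1c(OC)cc(OC)cc1OC)cc2OC)=CC3=O | intermediate
11 | 5-[2,6-dimethoxy-4-(2,4,6-trimethoxyphenoxy)phenoxy]-2,3-dimethoxybenzene-1,4-diol (trimer ABC hydroquinone) | COc3c(OC)c(O)c(Oc2c(OC)cc(Oc1c(OC)cc(OC)cc1OC)cc2OC)cc3O | intermediate
12 | 6-[2,6-dimethoxy-4-(2,4,6-trimethoxyphenoxy)phenoxy]-2,3,4-trimethoxyphenol (trimer ABC phenol) | Oc3c(OC)c(OC)c(OC)cc3Oc2c(OC)cc(Oc1c(OC)cc(OC)cc1OC)cc2OC | intermediate
13 | (E)-1,2-dichloro-1-(ABCD-oxy)ethene (dichlorovinyl ether of tetramer ABCD at the D4 oxygen) | Cl/C=C(Cl)\Oc4c(OC)cc(Oc3c(OC)c(OC)c(OC)cc3Oc2c(OC)cc(Oc1c(OC)cc(OC)cc1OC)cc2OC)cc4OC | intermediate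
14 | lithium (ABCD-oxy)acetylide (not isolated) | [Li]C#COc4c(OC)cc(Oc3c(OC)c(OC)c(OC)cc3Oc2c(OC)cc(Oc1c(OC)cc(OC)cc1OC)cc2OC)cc4OC | intermediate
15 | racemic 4-hydroxy-2,3-dimethoxy-4-[(ABCD-oxy)ethynyl]cyclobut-2-en-1-one | COC5=C(OC)C(O)(C#COc4c(OC)cc(Oc3c(OC)c(OC)c(OC)cc3Oc2c(OC)cc(Oc1c(OC)cc(OC)cc1OC)cc2OC)cc4OC)C5=O | intermediate
16 | 5-(ABCD-oxy)-2,3-dimethoxy-1,4-benzoquinone (pentamer quinone) | COC5=C(OC)C(=O)C(Oc4c(OC)cc(Oc3c(OC)c(OC)c(OC)cc3Oc2c(OC)cc(Oc1c(OC)cc(OC)cc1OC)cc2OC)cc4OC)=CC5=O | intermediate
17 | 5-(ABCD-oxy)-2,3-dimethoxybenzene-1,4-diol (pentamer hydroquinone) | COc5c(OC)c(O)c(Oc4c(OC)cc(Oc3c(OC)c(OC)c(OC)cc3Oc2c(OC)cc(Oc1c(OC)cc(OC)cc1OC)cc2OC)cc4OC)cc5O | intermediate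
18 | 6-(ABCD-oxy)-2,3,4-trimethoxyphenol (pentamer ABCDE phenol) | Oc5c(OC)c(OC)c(OC)cc5Oc4c(OC)cc(Oc3c(OC)c(OC)c(OC)cc3Oc2c(OC)cc(Oc1c(OC)cc(OC)cc1OC)cc2OC)cc4OC | intermediate
19 | (3,4,5-trimethoxyphenyl)boronic acid | COc1cc(B(O)O)cc(OC)c1OC | starting material
20 | 5-bromo-1,3-dimethoxy-2-(3,4,5-trimethoxyphenoxy)benzene (dimer FG bromide) | COc1cc(Br)cc(OC)c1Oc1cc(OC)c(OC)c(OC)c1 | intermediate
21 | octadeca-O-methyl ether of the target | COc1cc(OC)c(Oc2cc(OC)c(Oc3cc(OC)c(OC)c(OC)c3Oc3cc(OC)c(Oc4cc(OC)c(OC)c(OC)c4Oc4cc(OC)c(Oc5cc(OC)c(OC)c(OC)c5)c(OC)c4)c(OC)c3)c(OC)c2)c(OC)c1 | intermediate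
22 | CNP0292517.0 | Oc1cc(O)c(Oc2cc(O)c(Oc3cc(O)c(O)c(O)c3Oc3cc(O)c(Oc4cc(O)c(O)c(O)c4Oc4cc(O)c(Oc5cc(O)c(O)c(O)c5)c(O)c4)c(O)c3)c(O)c2)c(O)c1 | target

## Step count and least certain steps

Total: 14 steps. Longest linear sequence: 13 steps (steps 1 to 11, then 13 and 14); step 12 is the only side branch.

Step 9 (key step). The closure may take the five-membered course: an ynol ether is nucleophilic at the carbon remote from oxygen, so a polar attack of that carbon on the ketene could compete with the six-membered closure, and the ketene or the ynol ether may oligomerise at 138 °C. The fallback makes the D4–O–E1 ether by coupling and sets out from 13. Aqueous acid (aq HCl, THF, 40 °C) should hydrate the α-chloro enol ether to the chloroacetate of the tetramer ABCD phenol F1, and K2CO3 in MeOH should release the tetramer ABCD phenol F2. Commercial 2,3,4-trimethoxyphenol would be iodinated at the free position ortho to the hydroxyl (I2, aq NaHCO3) to give 6-iodo-2,3,4-trimethoxyphenol F3 and benzylated (BnBr, K2CO3, DMF) to 2-(benzyloxy)-1-iodo-3,4,5-trimethoxybenzene F4. Ullmann coupling of F2 with F4 (CuI, picolinic acid, K3PO4, DMSO, 110 °C) would give the pentamer ABCDE benzyl ether F5, a slower tri-ortho-substituted coupling of known type. Hydrogenolysis (H2, Pd/C) comes back to the route at 18.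

Step 7 (the same holds for step 2). The dichlorovinyl ether may not survive the coupling: hot phosphate in DMSO could remove the vinyl proton, after which chloride or the aryloxide is expelled, or copper could insert into the enol C–Cl bond. The fallback replaces the hot, basic coupling by an oxidative coupling at room temperature and sets out from 12. Commercial 2,6-dimethoxy-4-(4,4,5,5-tetramethyl-1,3,2-dioxaborolan-2-yl)phenol would be treated with 2 under the conditions of step 1 to give 2-(4-{[(E)-1,2-dichloroethenyl]oxy}-3,5-dimethoxyphenyl)-4,4,5,5-tetramethyl-1,3,2-dioxaborolane F6. NaIO4 and NH4OAc in aqueous acetone would free (4-{[(E)-1,2-dichloroethenyl]oxy}-3,5-dimethoxyphenyl)boronic acid F7. Chan–Lam coupling of 12 with F7 (Cu(OAc)2, pyridine, 4 Å MS, CH2Cl2, air, rt) comes back at 13; if step 2 is the one that fails, the same coupling of 5 with F7 comes back at 6.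

Step 13. Coordination and reductive elimination may be slow with the most hindered phenoxide of the route, so debromination of 20 or oxidation of the electron-rich phenoxide may overtake the coupling. The fallback changes the polarity of the aryl partner and sets out from 20: bromine–lithium exchange and borylation (n-BuLi, THF, −78 °C; B(OiPr)3; aq NH4Cl) would give [3,5-dimethoxy-4-(3,4,5-trimethoxyphenoxy)phenyl]boronic acid F8. A Chan–Lam coupling of 18 with F8 (Cu(OAc)2, pyridine, 4 Å MS, CH2Cl2, air, rt) comes back at 21.

Step 11 (the same holds for step 6). Site selection between the two hydroxyls may be incomplete, with methylation of the E6 oxygen or double methylation, and air may re-oxidise the hydroquinone. The fallback uses a reagent that responds far more strongly to crowding and sets out from 17: TIPSCl and imidazole in DMF should silylate only the E3 oxygen, giving the E3 triisopropylsilyl ether of the pentamer with free E6 hydroxyl F9. Chan–Lam coupling with F8 at room temperature, which spares the silyl ether from hot phosphate, would give the heptamer with E3 triisopropylsilyl ether and seventeen methyl ethers F10. BBr3 followed by the methanolic work-up should cleave the methyl ethers and the silyl ether together and comes back at 22.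

Step 14. Cleavage of eighteen methyl ethers may stop short as partly demethylated borates precipitate, and the free polyphenol may be oxidised during isolation. The fallback changes the isolation and sets out from 21: after the BBr3 treatment the crude polyphenol would not be isolated but acetylated (Ac2O, pyridine) to the octadecaacetate of the target F11, which is stable to air and can be chromatographed. Acid methanolysis (HCl in MeOH, Ar) comes back at 22.

## Further compounds

F1 | step 9 | chloroacetate of the tetramer ABCD phenol (ABCD-oxy 2-chloroacetate) | ClCC(=O)Oc4c(OC)cc(Oc3c(OC)c(OC)c(OC)cc3Oc2c(OC)cc(Oc1c(OC)cc(OC)cc1OC)cc2OC)cc4OC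
F2 | step 9 | tetramer ABCD phenol (4-{6-[2,6-dimethoxy-4-(2,4,6-trimethoxyphenoxy)phenoxy]-2,3,4-trimethoxyphenoxy}-2,6-dimethoxyphenol) | Oc4c(OC)cc(Oc3c(OC)c(OC)c(OC)cc3Oc2c(OC)cc(Oc1c(OC)cc(OC)cc1OC)cc2OC)cc4OC
F3 | step 9 | 6-iodo-2,3,4-trimethoxyphenol | COc1cc(I)c(O)c(OC)c1OC
F4 | step 9 | 2-(benzyloxy)-1-iodo-3,4,5-trimethoxybenzene | COc1cc(I)c(OCc2ccccc2)c(OC)c1OC
F5 | step 9 | pentamer ABCDE benzyl ether (benzyl ether of 18 at the E6 oxygen) | COc5cc(Oc4c(OC)cc(Oc3c(OC)c(OC)c(OC)cc3Oc2c(OC)cc(Oc1c(OC)cc(OC)cc1OC)cc2OC)cc4OC)c(OCc6ccccc6)c(OC)c5OC
F6 | step 7 | 2-(4-{[(E)-1,2-dichloroethenyl]oxy}-3,5-dimethoxyphenyl)-4,4,5,5-tetramethyl-1,3,2-dioxaborolane | Cl/C=C(Cl)\Oc1c(OC)cc(cc1OC)B1OC(C)(C)C(C)(C)O1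
F7 | step 7 | (4-{[(E)-1,2-dichloroethenyl]oxy}-3,5-dimethoxyphenyl)boronic acid | Cl/C=C(Cl)\Oc1c(OC)cc(B(O)O)cc1OC
F8 | step 13 | [3,5-dimethoxy-4-(3,4,5-trimethoxyphenoxy)phenyl]boronic acid | COc1cc(B(O)O)cc(OC)c1Oc1cc(OC)c(OC)c(OC)c1
F9 | step 11 | E3 triisopropylsilyl ether of the pentamer with free E6 hydroxyl | CC(C)[Si](C(C)C)(C(C)C)Oc5cc(Oc4c(OC)cc(Oc3c(OC)c(OC)c(OC)cc3Oc2c(OC)cc(Oc1c(OC)cc(OC)cc1OC)cc2OC)cc4OC)c(O)c(OC)c5OC
F10 | step 11 | heptamer with E3 triisopropylsilyl ether and seventeen methyl ethers | CC(C)[Si](C(C)C)(C(C)C)Oc5cc(Oc4c(OC)cc(Oc3c(OC)c(OC)c(OC)cc3Oc2c(OC)cc(Oc1c(OC)cc(OC)cc1OC)cc2OC)cc4OC)c(Oc6cc(OC)c(Oc7cc(OC)c(OC)c(OC)c7)c(OC)c6)c(OC)c5OC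
F11 | step 14 | octadecaacetate of the target | CC(=O)Oc1cc(OC(C)=O)c(Oc2cc(OC(C)=O)c(Oc3cc(OC(C)=O)c(OC(C)=O)c(OC(C)=O)c3Oc3cc(OC(C)=O)c(Oc4cc(OC(C)=O)c(OC(C)=O)c(OC(C)=O)c4Oc4cc(OC(C)=O)c(Oc5cc(OC(C)=O)c(OC(C)=O)c(OC(C)=O)c5)c(OC(C)=O)c4)c(OC(C)=O)c3)c(OC(C)=O)c2)c(OC(C)=O)c1
A1 | alternative 1 | 2,4,6-trifluorobenzaldehyde | O=Cc1c(F)cc(F)cc1F
A2 | alternative 1 | 2,6-dimethoxy-4-(2,4,6-trimethoxyphenoxy)benzaldehyde | COc1cc(OC)c(Oc2cc(OC)c(C=O)c(OC)c2)c(OC)c1
A3 | alternative 1 | dimer AB phenol (2,6-dimethoxy-4-(2,4,6-trimethoxyphenoxy)phenol) | COc1cc(OC)c(Oc2cc(OC)c(O)c(OC)c2)c(OC)c1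
A4 | alternative 2 | dimethyl 2-(hexamer BCDEFG-oxy)-3,5-dioxoheptanedioate (racemic at C2) | COC(=O)CC(=O)CC(=O)C(Oc2cc(OC)c(Oc3cc(OC)c(OC)c(OC)c3Oc3cc(OC)c(Oc4cc(OC)c(OC)c(OC)c4Oc4cc(OC)c(Oc5cc(OC)c(OC)c(OC)c5)c(OC)c4)c(OC)c3)c(OC)c2)C(=O)OC
A5 | alternative 2 | heptamer with ring A as methyl 3-aryloxy-2,4,6-trihydroxybenzoate | COC(=O)c1c(O)cc(O)c(Oc2cc(OC)c(Oc3cc(OC)c(OC)c(OC)c3Oc3cc(OC)c(Oc4cc(OC)c(OC)c(OC)c4Oc4cc(OC)c(Oc5cc(OC)c(OC)c(OC)c5)c(OC)c4)c(OC)c3)c(OC)c2)c1O
A6 | alternative 3 | dimethyl (E)-3-(trimer ABC-oxy)pent-2-enedioate | COC(=O)/C=C(\CC(=O)OC)Oc3c(OC)c(OC)c(OC)cc3Oc2c(OC)cc(Oc1c(OC)cc(OC)cc1OC)cc2OC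
A7 | alternative 3 | 2-(trimer EFG-oxy)propanedioyl dichloride | ClC(=O)C(C(Cl)=O)Oc4cc(OC)c(OC)c(OC)c4Oc5cc(OC)c(Oc6cc(OC)c(OC)c(OC)c6)c(OC)c5
A8 | alternative 3 | heptamer with ring D as dimethyl 4,6-dihydroxy-2,5-bis(aryloxy)isophthalate | COC(=O)c7c(O)c(Oc4cc(OC)c(OC)c(OC)c4Oc5cc(OC)c(Oc6cc(OC)c(OC)c(OC)c6)c(OC)c5)c(O)c(C(=O)OC)c7Oc3c(OC)c(OC)c(OC)cc3Oc2c(OC)cc(Oc1c(OC)cc(OC)cc1OC)cc2OC
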